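all flasks: electrophile 0.50 mM
- Wednesday's: nucleophile 2.8 equiv; protic impurity 0.25 mM; run made earlier
- Sunday's: nucleophile 11 equiv; protic impurity 0.25 mM; run made earlier
- beta: nucleophile 2.50 equiv; protic impurity 0.250 mM; time 3.0 min
- theta: nucleophile 5.00 equiv; protic impurity 0.250 mM; time 3.0 min
- alpha: nucleophile 10.0 equiv; protic impurity 0.250 mM; time 3.0 min

| run | time / min | electrophile / % | target / % |
|---|---|---|---|
| Wednesday's | 0.417 | 46.5 | 53.1 |
| Wednesday's | 1.00 | 33.0 | 66.7 |
| Wednesday's | 2.00 | 26.0 | 73.5 |
| Wednesday's | 3.00 | 23.9 | 75.9 |
| Sunday's | 0.417 | 9.8 | 90.1 |
| Sunday's | 1.00 | 3.4 | 97.0 |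
| Sunday's | 2.00 | 2.3 | 99.8 |
| Sunday's | 3.00 | 0.4 | 99.3 |

(readings scatter by 0.5 percentage points)



1. part of the electrophile that has reacted at the end, beta
2. part of the electrophile that has reacted at the end, theta
3. part of the electrophile that has reacted at the end, alpha
4. what raising the equivalents of nucleophile from its lowest to its highest value here does to the part of the electrophile that has reacted (changes below 5 percentage points count as none) (it rises / no change / it falls)

What strikes me first is how slow the end of Wednesday's run is. I go up the ladder from fastest to slowest, reading each half-life of the electrophile off the runs. Early in Sunday's run, with 11 equiv of nucleophile, it is about 0.124 min. Early in Wednesday's run, with 2.8 equiv, it is longer, about 0.377 min. Between Wednesday's last two readings it is about 8.23 min, much longer again, and longer than the whole 3.0 min of the new flasks. Pseudo-first-order decay keeps a single half-life and Wednesday's run does not, so I read that run as a quick burst followed by a near standstill. Sunday's electrophile, by contrast, still falls from 3.4% at 1.00 min to 0.4% at 3.00 min.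

I measure what a run has done by a given moment as a dose: the natural logarithm of electrophile charged over electrophile left. At 0.417 min the doses are 0.766 for Wednesday's run and 2.32 for Sunday's. The dose exponent, the power of the equivalents by which the dose grows, is then 0.811. Wednesday's dose at 3.00 min is 1.43. Going round once more, I put the rule back on Sunday's run: it gives a dose of 4.34, so 1.30% left, against a last reading of 0.4% with a scatter of 0.5 percentage points, which is rough but usable. Scaled the same way, I expect 72.9% reacted in beta, 89.9% in theta and 98.2% in alpha, a rise of 25 points.

The forecast gives 73%, 89.5% and 98%; of raising the equivalents it says it rises, in its words: “Conversion therefore rises with equivalents.”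

The flasks give 70.3%, 94.3% and 99.1%; as for raising the equivalents, it rises, by 29 points.

    electrophile + nucleophile → acid set free + target (k = 52.0 M⁻¹ s⁻¹)
    nucleophile + acid set free ⇌ protonated nucleophile, settled at all times (K = 2.40 × 10⁶ M⁻¹)
    nucleophile + protic impurity → quenched reagent (k = 520 M⁻¹ s⁻¹)
    2 nucleophile → self-condensation product (k = 16.0 M⁻¹ s⁻¹)

In alpha at 0.0832 min, the rate at which nucleophile goes to self-condensation product is 6.8 times the rate at which it goes to target. At 3.00 min, 2.92% of alpha's charge of nucleophile stands free. Alpha's dose, read back from its result, is 4.67. Scaling that by the exponent to a neighbour flask, alpha with 2.50 equiv of nucleophile, gives a dose of 1.52, so 78.1% reacted. The neighbour gives 70.3%.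

The earlier runs and the new flask were generated by integration for substances that don't exist; noise was put on by code.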